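Sceptrin is C2-symmetric. The axis passes through the midpoints of the cyclobutane bonds C(imidazolyl)–C(imidazolyl) and C(CH2N)–C(CH2N), so cutting these two bonds gives two identical hymenidin halves. The key step is an enantioselective head-to-head [2+2] photodimerisation under an iridium triplet sensitiser and a chiral phosphoric acid. It forms both bonds, the all-trans cyclobutane and all four stereocentres in one operation, with both pyrroles and both imidazoles already in place. Its precursor is an (E)-alkene monomer whose 2-aminoimidazole is masked as an imidazo[1,2-a]pyrimidine. The basic imidazole nitrogen and the pyrrole N–H/amide N–H cleft are the handles for the chiral phosphate. Hydrazine finally removes both temporary pyrimidine rings.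

Key step: step 4

The enantiomer of the phosphoric acid is chosen to lead to the enantiomer drawn. Both antipodes of the acid are commercial.

Step 1
Reactants: 1 4-bromo-2-(trichloroacetyl)-1H-pyrrole; 2 allylamine
Product: 3 N-allyl-4-bromo-1H-pyrrole-2-carboxamide
Conditions: 2 (1.2 equiv), MeCN, 0 °C to rt
Reagents that add atoms: none
Why: Haloform-type acyl substitution, in which the primary amine adds to the trichloromethyl ketone and the CCl3 group leaves as chloroform, should give the amide without coupling reagent and without protection of the pyrrole N–H; no stereocentre is formed.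

Step 2
Reactants: 4 imidazo[1,2-a]pyrimidine
Product: 5 3-iodoimidazo[1,2-a]pyrimidine
Conditions: NIS (1.05 equiv), MeCN, rt, dark
Reagents that add atoms: N-iodosuccinimide, O=C1CCC(=O)N1I
Why: Electrophilic aromatic iodination should take place at C3, the enamine-like and most nucleophilic position of the five-membered ring.

Step 3
Reactants: 3 N-allyl-4-bromo-1H-pyrrole-2-carboxamide; 5 3-iodoimidazo[1,2-a]pyrimidine
Product: 6 (E)-4-bromo-N-[3-(imidazo[1,2-a]pyrimidin-3-yl)prop-2-en-1-yl]-1H-pyrrole-2-carboxamide
Conditions: Pd(OAc)2 (5 mol %), n-Bu4NCl (1 equiv), NaHCO3 (2.5 equiv), DMF, 70 °C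
Reagents that add atoms: none
Why: Mizoroki–Heck reaction under Jeffery conditions, in which oxidative addition to the C–I bond is much faster than to the electron-rich pyrrole C–Br bond, and syn insertion at the terminal carbon followed by syn β-hydride elimination from the heteroaryl-bearing carbon should give the conjugated (E)-alkene.

Step 4
Reactants: 6 (E)-4-bromo-N-[3-(imidazo[1,2-a]pyrimidin-3-yl)prop-2-en-1-yl]-1H-pyrrole-2-carboxamide (two molecules)
Product: 8 (1R,2R,3S,4S)-configured all-trans head-to-head dimer of 6, via triplet 1,4-diradical 7 (not isolated)
Conditions: TRIP (20 mol %, the enantiomer that delivers the drawn dimer), fac-Ir(ppy)3 (1 mol %), CH2Cl2 (0.02 M), Ar, 450 nm LED, −40 °C; chromatography, recrystallisation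
Reagents that add atoms: none
Why: Proposed new method: the phosphoric acid protonates the basic imidazole-type nitrogen N1 of one monomer and its phosphate oxygen accepts the pyrrole N–H/amide N–H cleft of a second monomer, so that a ternary complex holds the two alkenes head to head inside the chiral pocket before light is absorbed. Ir(ppy)3 excited at 450 nm transfers triplet energy (Dexter) to the alkenyl-azaarene, the short-lived twisted triplet is trapped by the pre-associated partner through bond formation between the two CH2N-bearing carbons to give the doubly heteroaryl-stabilised 1,4-diradical 7, and after intersystem crossing the two heteroaryl-bearing carbons recombine, so the cyclobutane is closed by an intermolecular stepwise [2+2] cycloaddition whose ring-closing event is a 1,4-diradical recombination. The closest known reaction types are the racemic Ir-sensitised head-to-head [2+2] dimerisation of β-substituted alkenyl(hetero)arenes and the enantioselective [2+2] photocycloaddition of alkenylpyridines with N–H-bearing alkenes under an Ir sensitiser and a chiral phosphoric acid; new is their merger into an enantioselective homodimerisation of an alkenyl-imidazopyrimidine. The two CH2N-bearing stereocentres (both R) are set in the first bond formation, where the 3,3'-aryl groups of the phosphate leave one face of each alkene carbon open, and the two heteroaryl-bearing stereocentres (both S) are set in the recombination under substrate control, each radical centre turning its heteroaryl group trans to both ring neighbours. The step needs head-to-head regioselectivity (secured by heteroaryl stabilisation of both radical centres), all-trans diastereoselectivity (the unlike-configured diradical could only close to a ring with cis CH2N arms and should rather fragment back to monomer) and enantioselectivity (dilution and low temperature disfavour the diffusion-dependent acid-free background). E/Z photoisomerisation of 6 is harmless because both isomers reach the same twisted triplet, and the C–Br bonds should persist because no sacrificial reductant is present.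

Step 5
Reactants: 8 (1R,2R,3S,4S)-configured all-trans head-to-head dimer of 6
Product: 9 sceptrin
Conditions: N2H4·H2O (excess), EtOH, 80 °C
Reagents that add atoms: none
Why: Hydrazinolytic unmasking of imidazo[1,2-a]pyrimidines, in which hydrazine adds to the electrophilic pyrimidine carbons, opens each pyrimidine ring and carries off its three-carbon unit as pyrazole, should free both 2-aminoimidazoles while the secondary amides, the C–Br bonds and the four cyclobutane stereocentres (no acidic C–H) stay untouched.

Compound list
1 | 4-bromo-2-(trichloroacetyl)-1H-pyrrole | O=C(c1cc(Br)c[nH]1)C(Cl)(Cl)Cl | starting material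
2 | allylamine | C=CCN | starting material
3 | N-allyl-4-bromo-1H-pyrrole-2-carboxamide | C=CCNC(=O)c1cc(Br)c[nH]1 | intermediate
4 | imidazo[1,2-a]pyrimidine | c1cnc2nccn2c1 | starting material
5 | 3-iodoimidazo[1,2-a]pyrimidine | Ic1cnc2ncccn12 | intermediate
6 | (E)-4-bromo-N-[3-(imidazo[1,2-a]pyrimidin-3-yl)prop-2-en-1-yl]-1H-pyrrole-2-carboxamide | O=C(NC/C=C/c1cnc2ncccn12)c1cc(Br)c[nH]1 | intermediate
7 | triplet 1,4-diradical, new bond between the two CH2N-bearing carbons (configured as in 8), radical centres on the two heteroaryl-bearing carbons | c1cnc2ncc([CH][C@H](CNC(=O)c3cc(Br)c[nH]3)[C@@H](CNC(=O)c3cc(Br)c[nH]3)[CH]c3cnc4ncccn34)n2c1 | intermediate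
8 | N,N'-{[(1R,2R,3S,4S)-3,4-bis(imidazo[1,2-a]pyrimidin-3-yl)cyclobutane-1,2-diyl]bis(methylene)}bis(4-bromo-1H-pyrrole-2-carboxamide), all-trans | c1cnc2ncc([C@H]3[C@H](CNC(=O)c4cc(Br)c[nH]4)[C@@H](CNC(=O)c4cc(Br)c[nH]4)[C@@H]3c3cnc4ncccn34)n2c1 | intermediate
9 | sceptrin, N,N'-{[(1R,2R,3S,4S)-3,4-bis(2-amino-1H-imidazol-5-yl)cyclobutane-1,2-diyl]bis(methylene)}bis(4-bromo-1H-pyrrole-2-carboxamide) | Nc1ncc([C@H]2[C@H](CNC(=O)c3cc(Br)c[nH]3)[C@@H](CNC(=O)c3cc(Br)c[nH]3)[C@@H]2c2cnc(N)[nH]2)[nH]1 | target

Total step count: 5. Longest linear sequence: 4 (step 1 or 2, then steps 3, 4, 5).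

Steps most likely to fail

Step 4. Enantiofacial discrimination may be weak, because acid-free, self-associated monomer pairs can dimerise in the background and the equally basic product can bind the acid. The triplet may also decay by E/Z isomerisation faster than it is trapped. The fallback uses known chemistry and replaces asymmetric catalysis by racemic synthesis plus resolution. It sets out from 6. Acid-free sensitised dimerisation (fac-Ir(ppy)3, MeOH, concentrated, 450 nm, rt) should give the all-trans head-to-head dimer as the racemate, that is 8 together with its mirror image ent-8 F1. Preparative chromatography on a polysaccharide chiral stationary phase (SFC, amine additive) separates the two, and the route is rejoined at 8.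

Step 3. Re-insertion of Pd–H may move the double bond toward nitrogen, insertion may occur in the branched sense, or coordination of the azaarene to palladium may slow turnover. The fallback fixes position and geometry of the alkene before the coupling. It sets out from 1. Acylation of propargylamine with 1 (MeCN, rt) gives the N-propargyl amide F2. Zirconium-catalysed syn hydroboration (HBpin in excess to allow for the N–H groups, Cp2ZrHCl cat., Et3N cat., 60 °C) gives the (E)-alkenylboronate F3. Suzuki–Miyaura coupling of F3 with 5 (Pd(dppf)Cl2, K3PO4, dioxane/H2O, 60 °C), selective for C–I over the pyrrole C–Br, comes back to the route at 6.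

Step 5. The second pyrimidine ring may open only sluggishly, and prolonged heating may start hydrazinolysis of the pyrrole amides. The fallback brings hydrazine in before the bromopyrrole amides exist, and the cyclobutane remains the last ring that is closed.
- It sets out from 5. Mizoroki–Heck coupling with tert-butyl allylcarbamate under the conditions of step 3 gives the Boc monomer F4.
- Dimerisation by the method of step 4, with the carbamate N–H as donor to the phosphate (or by the fallback of step 4), gives the Boc dimer F5.
- Hydrazine (EtOH, 80 °C) gives the bis(2-aminoimidazole) biscarbamate F6.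
- HCl in dioxane gives the tetraamine F7, handled as its hydrochloride.
- Acylation with 1 (2 equiv, Na2CO3, DMF, rt) should be selective for the aliphatic amines over the weakly nucleophilic 2-aminoimidazoles, and it comes back to the route at 9.

Further compounds
F1 | step 4 | ent-8, (1S,2S,3R,4R)-configured all-trans head-to-head dimer of 6 | c1cnc2ncc([C@@H]3[C@@H](CNC(=O)c4cc(Br)c[nH]4)[C@H](CNC(=O)c4cc(Br)c[nH]4)[C@H]3c3cnc4ncccn34)n2c1
F2 | step 3 | 4-bromo-N-(prop-2-yn-1-yl)-1H-pyrrole-2-carboxamide | C#CCNC(=O)c1cc(Br)c[nH]1
F3 | step 3 | (E)-4-bromo-N-[3-(4,4,5,5-tetramethyl-1,3,2-dioxaborolan-2-yl)prop-2-en-1-yl]-1H-pyrrole-2-carboxamide | CC1(C)OB(/C=C/CNC(=O)c2cc(Br)c[nH]2)OC1(C)C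
F4 | step 5 | tert-butyl (E)-[3-(imidazo[1,2-a]pyrimidin-3-yl)prop-2-en-1-yl]carbamate | CC(C)(C)OC(=O)NC/C=C/c1cnc2ncccn12
F5 | step 5 | di-tert-butyl {[(1R,2R,3S,4S)-3,4-bis(imidazo[1,2-a]pyrimidin-3-yl)cyclobutane-1,2-diyl]bis(methylene)}dicarbamate | c1cnc2ncc([C@H]3[C@H](CNC(=O)OC(C)(C)C)[C@@H](CNC(=O)OC(C)(C)C)[C@@H]3c3cnc4ncccn34)n2c1
F6 | step 5 | di-tert-butyl {[(1R,2R,3S,4S)-3,4-bis(2-amino-1H-imidazol-5-yl)cyclobutane-1,2-diyl]bis(methylene)}dicarbamate | Nc1ncc([C@H]2[C@H](CNC(=O)OC(C)(C)C)[C@@H](CNC(=O)OC(C)(C)C)[C@@H]2c2cnc(N)[nH]2)[nH]1
F7 | step 5 | 5,5'-[(1S,2S,3R,4R)-3,4-bis(aminomethyl)cyclobutane-1,2-diyl]bis(1H-imidazol-2-amine) | Nc1ncc([C@H]2[C@H](CN)[C@@H](CN)[C@@H]2c2cnc(N)[nH]2)[nH]1
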